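**Retrosynthetic overview**
- Target ⇐ selective benzoylation of the primary (C7) hydroxyl of the C5-monobenzoate tetrol ⇐ hydrolysis of both acetonides of a tricyclic carbasugar carrying the C5 benzoate.
- The cyclohexene is the only ring built, and it is formed last, by ring-closing metathesis (C1=C2) of a 1,7-diene; the dioxolane and 1,3-dioxane rings are bought in with the two building blocks.
- Diene ⇐ Wittig methylenation of a β-silyloxy ketone ⇐ intermolecular (S)-proline aldol reaction forming C5–C6 between 2,2-dimethyl-1,3-dioxan-5-one (C1, C6, C7) and (4R,5S)-2,2-dimethyl-5-vinyl-1,3-dioxolane-4-carbaldehyde (C2–C5).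
- Aldehyde ⇐ dimethyl 2,3-O-isopropylidene-L-tartrate (supplies C3 and C4) by reduction, monosilylation, oxidation, methylenation, desilylation, oxidation.

Assumption: the target is read from the SMILES as [(3S,4R,5R,6R)-5-(benzoyloxy)-3,4,6-trihydroxycyclohex-1-en-1-yl]methyl benzoate; locants C1–C7 in the names of 12–16 are those of the target (C1 carries the exocyclic C7H2O, C2 is the vinylic CH, C3–C6 carry O3–O6).

**Route**

Step 1
Reactants: 1 dimethyl (4R,5R)-2,2-dimethyl-1,3-dioxolane-4,5-dicarboxylate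
Product: 2 [(4S,5S)-2,2-dimethyl-1,3-dioxolane-4,5-diyl]dimethanol
Conditions: LiAlH4, THF, 0 °C → reflux; then H2O
Reagents that add atoms: none
Why: Hydride reduction of both esters (LiAlH4 ester reduction) leaves the acetonide and both stereocentres untouched, the descriptors changing to S,S only through the CIP priorities.

Step 2
Reactants: 2 [(4S,5S)-2,2-dimethyl-1,3-dioxolane-4,5-diyl]dimethanol
Product: 3 {(4S,5S)-5-[(tert-butyldimethylsilyloxy)methyl]-2,2-dimethyl-1,3-dioxolan-4-yl}methanol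
Conditions: NaH (1.0 equiv), THF, 0 °C → rt; then TBSCl (1.0 equiv)
Reagents that add atoms: tert-butyldimethylsilyl chloride (TBSCl), CC(C)(C)[Si](C)(C)Cl
Why: Monosilylation through the sparingly soluble monosodium alkoxide (McDougal monoprotection of a symmetrical diol) stops cleanly at the mono-TBS ether, and because the two hydroxymethyl groups of this C2-symmetric diol are homotopic no stereochemical issue arises.

Step 3
Reactants: 3 {(4S,5S)-5-[(tert-butyldimethylsilyloxy)methyl]-2,2-dimethyl-1,3-dioxolan-4-yl}methanol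
Product: 4 (4R,5S)-5-[(tert-butyldimethylsilyloxy)methyl]-2,2-dimethyl-1,3-dioxolane-4-carbaldehyde
Conditions: (COCl)2, DMSO, CH2Cl2, −78 °C; Et3N, −78 → 0 °C
Reagents that add atoms: none
Why: Swern oxidation gives the α-alkoxy aldehyde at low temperature without epimerisation, the trans-dioxolane being in any case the thermodynamically preferred arrangement.

Step 4
Reactants: 4 (4R,5S)-5-[(tert-butyldimethylsilyloxy)methyl]-2,2-dimethyl-1,3-dioxolane-4-carbaldehyde
Product: 5 tert-butyl{[(4S,5S)-2,2-dimethyl-5-vinyl-1,3-dioxolan-4-yl]methoxy}dimethylsilane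
Conditions: Ph3PCH3Br, KN(SiMe3)2, THF, 0 °C; then 4, −78 °C → rt
Reagents that add atoms: methyltriphenylphosphonium bromide, C[P+](c1ccccc1)(c1ccccc1)c1ccccc1.[Br-]
Why: Wittig methylenation with the unstabilised ylide installs the terminal vinyl group (future C2) without disturbing the adjacent trans-dioxolane stereocentre.

Step 5
Reactants: 5 tert-butyl{[(4S,5S)-2,2-dimethyl-5-vinyl-1,3-dioxolan-4-yl]methoxy}dimethylsilane
Product: 6 [(4S,5S)-2,2-dimethyl-5-vinyl-1,3-dioxolan-4-yl]methanol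
Conditions: Bu4NF, THF, 0 °C → rt
Reagents that add atoms: none
Why: Fluoride-mediated desilylation, driven by Si–F bond formation, frees the primary alcohol while the acetonide and the vinyl group are inert.

Step 6
Reactants: 6 [(4S,5S)-2,2-dimethyl-5-vinyl-1,3-dioxolan-4-yl]methanol
Product: 7 (4R,5S)-2,2-dimethyl-5-vinyl-1,3-dioxolane-4-carbaldehyde
Conditions: (COCl)2, DMSO, CH2Cl2, −78 °C; Et3N, −78 → 0 °C; used crude at once
Reagents that add atoms: none
Why: A second Swern oxidation delivers the trans-configured 2,3-dialkoxypent-4-enal, which is taken on immediately to avoid hydration and evaporative loss of this small aldehyde.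

Step 7
Reactants: 7 (4R,5S)-2,2-dimethyl-5-vinyl-1,3-dioxolane-4-carbaldehyde; 8 2,2-dimethyl-1,3-dioxan-5-one (1.5 equiv)
Product: 9 (4S)-4-{(S)-hydroxy[(4S,5S)-2,2-dimethyl-5-vinyl-1,3-dioxolan-4-yl]methyl}-2,2-dimethyl-1,3-dioxan-5-one
Conditions: (S)-proline (30 mol %), DMF, 2 °C, 5 d
Reagents that add atoms: none
Why: In this proline-catalysed direct intermolecular aldol reaction (List–Houk enamine mechanism) the ring-locked E-enamine of 8 adds through the carboxylic-acid-hydrogen-bonded chair-like transition state to the Re face of aldehyde 7, giving the anti aldol with S configuration at both new centres (C6 and C5 of the target, so C5/C6 erythro and C4/C5 threo) under catalyst control that overrides the facial bias of the α-alkoxy aldehyde, the same pairing that leads from D-glyceraldehyde acetonide to the D-tagato series.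

Step 8
Reactants: 9 (4S)-4-{(S)-hydroxy[(4S,5S)-2,2-dimethyl-5-vinyl-1,3-dioxolan-4-yl]methyl}-2,2-dimethyl-1,3-dioxan-5-one
Product: 10 (4S)-4-{(S)-(tert-butyldimethylsilyloxy)[(4R,5S)-2,2-dimethyl-5-vinyl-1,3-dioxolan-4-yl]methyl}-2,2-dimethyl-1,3-dioxan-5-one
Conditions: TBSOTf, 2,6-lutidine, CH2Cl2, −78 → 0 °C
Reagents that add atoms: tert-butyldimethylsilyl trifluoromethanesulfonate (TBSOTf), CC(C)(C)[Si](C)(C)OS(=O)(=O)C(F)(F)F
Why: Silyl ether formation with the silyl triflate and a hindered pyridine base at low temperature caps the β-hydroxy ketone faster than retro-aldol cleavage or C6 epimerisation can occur (the dioxolane descriptor changes to 4R only through the CIP priorities).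

Step 9
Reactants: 10 (4S)-4-{(S)-(tert-butyldimethylsilyloxy)[(4R,5S)-2,2-dimethyl-5-vinyl-1,3-dioxolan-4-yl]methyl}-2,2-dimethyl-1,3-dioxan-5-one
Product: 11 (4R)-4-{(R)-(tert-butyldimethylsilyloxy)[(4R,5S)-2,2-dimethyl-5-vinyl-1,3-dioxolan-4-yl]methyl}-2,2-dimethyl-5-methylene-1,3-dioxane
Conditions: Ph3PCH3Br, KN(SiMe3)2, THF, 0 °C; then 10, −78 → 0 °C
Reagents that add atoms: methyltriphenylphosphonium bromide, C[P+](c1ccccc1)(c1ccccc1)c1ccccc1.[Br-]
Why: Wittig methylenation with Ph3P=CH2 turns the ketone carbon (future C1) into a 1,1-disubstituted alkene, low temperature and short exposure limiting C6 epimerisation and β-elimination of the silyloxy group (descriptors change only through the CIP priorities).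

Step 10
Reactants: 11 (4R)-4-{(R)-(tert-butyldimethylsilyloxy)[(4R,5S)-2,2-dimethyl-5-vinyl-1,3-dioxolan-4-yl]methyl}-2,2-dimethyl-5-methylene-1,3-dioxane
Product: 12 (3S,4R,5R,6R)-5-(tert-butyldimethylsilyloxy)-3,4:6,7-di-O-isopropylidene-1-(hydroxymethyl)cyclohex-1-ene-3,4,5,6-tetrol (tricycle: cyclohexene, trans-fused O3/O4 dioxolane, O6/O7 1,3-dioxane)
Conditions: second-generation Grubbs catalyst (H2IMes)(PCy3)Cl2Ru=CHPh (5–10 mol %), CH2Cl2 (0.005 M), 40 °C
Reagents that add atoms: none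
Why: In this ring-closing metathesis the ruthenium carbene loads on the monosubstituted vinyl group and closes the six-membered ring onto the 1,1-disubstituted alkene with loss of ethene, forming the trisubstituted C1=C2 bond without touching any stereocentre.

Step 11
Reactants: 12 (3S,4R,5R,6R)-5-(tert-butyldimethylsilyloxy)-3,4:6,7-di-O-isopropylidene-1-(hydroxymethyl)cyclohex-1-ene-3,4,5,6-tetrol
Product: 13 (3S,4S,5R,6R)-3,4:6,7-di-O-isopropylidene-1-(hydroxymethyl)cyclohex-1-ene-3,4,5,6-tetrol (free 5-OH)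
Conditions: Bu4NF, THF, rt
Reagents that add atoms: none
Why: Fluoride desilylation cleaves the secondary TBS ether while both acetonides survive, so only the C5 hydroxyl is exposed.

Step 12
Reactants: 13 (3S,4S,5R,6R)-3,4:6,7-di-O-isopropylidene-1-(hydroxymethyl)cyclohex-1-ene-3,4,5,6-tetrol
Product: 14 (3S,4R,5R,6R)-5-O-benzoyl-3,4:6,7-di-O-isopropylidene-1-(hydroxymethyl)cyclohex-1-ene-3,4,5,6-tetrol
Conditions: BzCl, pyridine, DMAP (cat.), CH2Cl2, 0 °C → rt
Reagents that add atoms: benzoyl chloride (BzCl), O=C(Cl)c1ccccc1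
Why: DMAP-catalysed acylation esterifies the single free hydroxyl, so the secondary benzoate is placed unambiguously at C5.

Step 13
Reactants: 14 (3S,4R,5R,6R)-5-O-benzoyl-3,4:6,7-di-O-isopropylidene-1-(hydroxymethyl)cyclohex-1-ene-3,4,5,6-tetrol
Product: 15 (3S,4R,5R,6R)-5-O-benzoyl-1-(hydroxymethyl)cyclohex-1-ene-3,4,5,6-tetrol
Conditions: AcOH/H2O 4:1, 45 °C; toluene co-evaporation
Reagents that add atoms: none
Why: Mild aqueous-acid acetal hydrolysis removes the strained trans-fused dioxolane and the 1,3-dioxane acetonide, while the benzoate is stable and migrates negligibly at this acidity.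

Step 14
Reactants: 15 (3S,4R,5R,6R)-5-O-benzoyl-1-(hydroxymethyl)cyclohex-1-ene-3,4,5,6-tetrol
Product: 16 [(3S,4R,5R,6R)-5-(benzoyloxy)-3,4,6-trihydroxycyclohex-1-en-1-yl]methyl benzoate
Conditions: BzCl (1.05 equiv), 2,4,6-collidine, CH2Cl2, −78 → −40 °C
Reagents that add atoms: benzoyl chloride (BzCl), O=C(Cl)c1ccccc1
Why: Kinetically controlled acylation with BzCl and a hindered pyridine base at low temperature esterifies the unhindered primary allylic C7 hydroxyl much faster than the three secondary hydroxyls, two of which flank the C5 benzoate.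

**Compound list**

1 | dimethyl (4R,5R)-2,2-dimethyl-1,3-dioxolane-4,5-dicarboxylate (dimethyl 2,3-O-isopropylidene-L-tartrate) | COC(=O)[C@@H]1OC(C)(C)O[C@H]1C(=O)OC | starting material
2 | [(4S,5S)-2,2-dimethyl-1,3-dioxolane-4,5-diyl]dimethanol | OC[C@@H]1OC(C)(C)O[C@H]1CO | intermediate
3 | {(4S,5S)-5-[(tert-butyldimethylsilyloxy)methyl]-2,2-dimethyl-1,3-dioxolan-4-yl}methanol | CC(C)(C)[Si](C)(C)OC[C@@H]1OC(C)(C)O[C@H]1CO | intermediate
4 | (4R,5S)-5-[(tert-butyldimethylsilyloxy)methyl]-2,2-dimethyl-1,3-dioxolane-4-carbaldehyde | CC(C)(C)[Si](C)(C)OC[C@@H]1OC(C)(C)O[C@H]1C=O | intermediate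
5 | tert-butyl{[(4S,5S)-2,2-dimethyl-5-vinyl-1,3-dioxolan-4-yl]methoxy}dimethylsilane | CC(C)(C)[Si](C)(C)OC[C@@H]1OC(C)(C)O[C@H]1C=C | intermediate
6 | [(4S,5S)-2,2-dimethyl-5-vinyl-1,3-dioxolan-4-yl]methanol | OC[C@@H]1OC(C)(C)O[C@H]1C=C | intermediate
7 | (4R,5S)-2,2-dimethyl-5-vinyl-1,3-dioxolane-4-carbaldehyde | O=C[C@@H]1OC(C)(C)O[C@H]1C=C | intermediate
8 | 2,2-dimethyl-1,3-dioxan-5-one | CC1(C)OCC(=O)CO1 | starting material
9 | (4S)-4-{(S)-hydroxy[(4S,5S)-2,2-dimethyl-5-vinyl-1,3-dioxolan-4-yl]methyl}-2,2-dimethyl-1,3-dioxan-5-one | C=C[C@@H]1OC(C)(C)O[C@H]1[C@H](O)[C@@H]2OC(C)(C)OCC2=O | intermediate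
10 | (4S)-4-{(S)-(tert-butyldimethylsilyloxy)[(4R,5S)-2,2-dimethyl-5-vinyl-1,3-dioxolan-4-yl]methyl}-2,2-dimethyl-1,3-dioxan-5-one | C=C[C@@H]1OC(C)(C)O[C@H]1[C@H](O[Si](C)(C)C(C)(C)C)[C@@H]2OC(C)(C)OCC2=O | intermediate
11 | (4R)-4-{(R)-(tert-butyldimethylsilyloxy)[(4R,5S)-2,2-dimethyl-5-vinyl-1,3-dioxolan-4-yl]methyl}-2,2-dimethyl-5-methylene-1,3-dioxane | C=C[C@@H]1OC(C)(C)O[C@H]1[C@H](O[Si](C)(C)C(C)(C)C)[C@@H]2OC(C)(C)OCC2=C | intermediate
12 | (3S,4R,5R,6R)-5-(tert-butyldimethylsilyloxy)-3,4:6,7-di-O-isopropylidene-1-(hydroxymethyl)cyclohex-1-ene-3,4,5,6-tetrol | C1=C2COC(C)(C)O[C@H]2[C@@H](O[Si](C)(C)C(C)(C)C)[C@@H]3OC(C)(C)O[C@H]31 | intermediate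
13 | (3S,4S,5R,6R)-3,4:6,7-di-O-isopropylidene-1-(hydroxymethyl)cyclohex-1-ene-3,4,5,6-tetrol | C1=C2COC(C)(C)O[C@H]2[C@@H](O)[C@@H]3OC(C)(C)O[C@H]31 | intermediate
14 | (3S,4R,5R,6R)-5-O-benzoyl-3,4:6,7-di-O-isopropylidene-1-(hydroxymethyl)cyclohex-1-ene-3,4,5,6-tetrol | C1=C2COC(C)(C)O[C@H]2[C@@H](OC(=O)c4ccccc4)[C@@H]3OC(C)(C)O[C@H]31 | intermediate
15 | (3S,4R,5R,6R)-5-O-benzoyl-1-(hydroxymethyl)cyclohex-1-ene-3,4,5,6-tetrol | OCC1=C[C@H](O)[C@@H](O)[C@H](OC(=O)c2ccccc2)[C@@H]1O | intermediate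
16 | [(3S,4R,5R,6R)-5-(benzoyloxy)-3,4,6-trihydroxycyclohex-1-en-1-yl]methyl benzoate | O=C(OCC1=C[C@H](O)[C@@H](O)[C@H](OC(=O)c2ccccc2)[C@@H]1O)c1ccccc1 | target

**Summary**

Total step count: 14. Longest linear sequence: 14 steps (1 → 16); the second building block 8 enters at step 7.

**Steps most likely to fail, with fallbacks**

Step 9 (methylenation of the hindered, base-sensitive ketone 10). The ylide may epimerise C6 or eliminate the β-silyloxy group. The fallback is a Peterson olefination. It sets out from 10: the non-basic organocerium reagent made from Me3SiCH2MgCl and CeCl3 (THF, −78 °C) adds to the ketone to give the β-hydroxysilane (4S)-4-{(S)-(tert-butyldimethylsilyloxy)[(4R,5S)-2,2-dimethyl-5-vinyl-1,3-dioxolan-4-yl]methyl}-2,2-dimethyl-5-[(trimethylsilyl)methyl]-1,3-dioxan-5-ol F1 (either configuration at the new carbinol carbon). KH in THF at 0 °C then brings about syn-elimination of silanolate and delivers 11, where the route resumes.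

Step 10 (ring-closing metathesis of 11). The diene is doubly ring-constrained: the product carries a trans-fused dioxolane, and one alkene is an exocyclic methylene on the dioxane. The fallback cyclises an unconstrained substrate instead. It sets out from 11: Bu4NF gives the alcohol (R)-[(4R)-2,2-dimethyl-5-methylene-1,3-dioxan-4-yl][(4S,5S)-2,2-dimethyl-5-vinyl-1,3-dioxolan-4-yl]methanol F2. BzCl/pyridine/DMAP converts it into (R)-[(4R)-2,2-dimethyl-5-methylene-1,3-dioxan-4-yl][(4R,5S)-2,2-dimethyl-5-vinyl-1,3-dioxolan-4-yl]methyl benzoate F3. AcOH/H2O (4:1, 45 °C) removes both acetonides to give the acyclic diene (3R,4R,5R,6S)-3,5,6-trihydroxy-2-(hydroxymethyl)octa-1,7-dien-4-yl benzoate F4. Ring-closing metathesis of this free polyol with the second-generation Hoveyda–Grubbs catalyst (H2IMes)Cl2Ru=CH(C6H4-2-OiPr) in degassed THF/CH2Cl2 at 40 °C, helped by the free allylic hydroxyl groups, gives 15 directly. The route is rejoined at 15, bypassing 12–14.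

Step 14 (benzoylation of one hydroxyl out of four). Acylation with BzCl may also touch O3, O4 or O6, or over-acylate. The fallback activates the alcohol instead of the acyl donor. It sets out from 15: Mitsunobu esterification (PhCO2H, PPh3, DIAD, 1.1 equiv each, THF, −20 → 0 °C) converts only the unhindered primary allylic hydroxyl into an alkoxyphosphonium ion, which benzoate displaces at the achiral C7 methylene. This arrives at the target 16; no new compound lies on this path (none F0).

**Further compounds**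

F1 | step 9 | (4S)-4-{(S)-(tert-butyldimethylsilyloxy)[(4R,5S)-2,2-dimethyl-5-vinyl-1,3-dioxolan-4-yl]methyl}-2,2-dimethyl-5-[(trimethylsilyl)methyl]-1,3-dioxan-5-ol | C=C[C@@H]1OC(C)(C)O[C@H]1[C@H](O[Si](C)(C)C(C)(C)C)[C@@H]2OC(C)(C)OCC2(O)C[Si](C)(C)C
F2 | step 10 | (R)-[(4R)-2,2-dimethyl-5-methylene-1,3-dioxan-4-yl][(4S,5S)-2,2-dimethyl-5-vinyl-1,3-dioxolan-4-yl]methanol | C=C[C@@H]1OC(C)(C)O[C@H]1[C@H](O)[C@@H]2OC(C)(C)OCC2=C
F3 | step 10 | (R)-[(4R)-2,2-dimethyl-5-methylene-1,3-dioxan-4-yl][(4R,5S)-2,2-dimethyl-5-vinyl-1,3-dioxolan-4-yl]methyl benzoate | C=C[C@@H]1OC(C)(C)O[C@H]1[C@H](OC(=O)c3ccccc3)[C@@H]2OC(C)(C)OCC2=C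
F4 | step 10 | (3R,4R,5R,6S)-3,5,6-trihydroxy-2-(hydroxymethyl)octa-1,7-dien-4-yl benzoate | C=C[C@H](O)[C@@H](O)[C@H](OC(=O)c1ccccc1)[C@H](O)C(=C)CO
F0 | step 14 | none | none
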